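How much D is left in the flask at 10 h, and is the flask still moving then?

| flask | D | G | remark | time |
|---|---|---|---|---|
| delta | 0.067 M | 0.20 M (in portions, 3) | run made earlier; portions every 1.0 h |  |
| beta | 0.15 M | 0.20 M (in portions, 3) | run made earlier; portions every 1.0 h |  |
| gamma | 0.10 M | 0.40 M (in portions, 3) | run made earlier; portions every 1.0 h |  |
| flask | 0.10 M | 0.200 M (in portions, 3) | the portions of G follow each other after 1.0 h, the first at the start | 10 h |
- delta (time / h: D / %, Q / %): 0.667: 77.2, 5.6; 2.00: 51.4, 10.2; 4.00: 34.0, 15.5; 6.00: 26.2, 14.9; 8.00: 21.0, 15.8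
- beta (time / h: D / %, Q / %): 0.667: 64.0, 4.4; 1.33: 45.3, 7.7; 2.50: 29.4, 10.5; 4.00: 20.8, 11.2; 8.00: 11.5, 11.6
- gamma (time / h: D / %, Q / %): 0.667: 69.8, 7.2; 2.00: 41.9, 13.4; 4.00: 26.2, 17.1; 6.00: 19.3, 17.5; 8.00: 14.6, 19.1

(each reading ± 0.5 percentage points)
- the state of affairs at 10 h: stopped, and by what, or still going (forward and back rates have come level / all of D has reacted / it is still moving)
- how much of the D has reacted by 10 h
- how much Q there is at 10 h, in percent of the D charged
- amount of Q if the flask were left three thousand times as long, in percent of the D charged
- percentages count the D that a species holds: one L counts as two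
- the analysis behind the earlier runs scatters by 0.5 percentage points, standard deviation
- steps thought possible: D + G -> Q; D -> E; 2 D -> L; Q <-> J; 2 G -> Z; G + Q -> X
- the reaction counts as stopped when no species that holds the D changes by six tenths of a point or more over the second half of the time

Let f be the fraction of the D charge still there and c that charge. Try the plainest curve: if D falls as its own square, then 1/f = 1 + k·c·t, with k constant. Read k from the last readings of the two runs that have the flask's G charge:

delta: k = 0.117 L mol⁻¹ min⁻¹
beta: k = 0.107 L mol⁻¹ min⁻¹
mean: k = 0.112 L mol⁻¹ min⁻¹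

Call this the mean loss constant, an apparent second-order rate constant. It replaces the whole curve by one number, so test it.

Object first that G may take D while it lasts, which would make k sag late. Read k early instead:

delta, 2.00 h: k = 0.118 L mol⁻¹ min⁻¹
beta, 2.50 h: k = 0.107 L mol⁻¹ min⁻¹

These early readings match the late ones within what the scatter allows, so no sag shows in delta or beta, though this does not say that G takes no D.

Object next that the constants differ between runs, and that gamma, with the flask's D and 0.40 M of G, reads 0.122 L mol⁻¹ min⁻¹, higher than either. Bracket the flask with the extremes: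

reckoned f in the flask at 10 h: 12.0% with gamma's constant, 13.5% with beta's

The spread is small, so commit to the mean:

f at 10 h = 13.0%, reacted 87.0%
f at half the time = 22.9%

Over the second half this reckoning has D in the flask fall by 10 percentage points, beyond the stopping mark, so by this estimate the flask is still moving. This reckoning says nothing of Q.

The forecast says it is still moving, with 87% reacted, 14.1% of Q at the asked time and 14.5% when left long. Its ground for D: “The D loss fits second order in all three runs”.

The result for the flask is this: it is still moving, with 86.9% reacted, 13.8% of Q at the asked time and 13.8% when left long.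

    D + G → Q (k = 0.0420 L mol⁻¹ min⁻¹)
    D → E (k = 4.00 × 10⁻⁴ min⁻¹)
    2 D → L (k = 0.0390 L mol⁻¹ min⁻¹)
    Q ⇌ J (K = 0.150, k = 0.00250 min⁻¹)
    2 G → Z (k = 0.340 L mol⁻¹ min⁻¹)
    G + Q → X (k = 0.0130 L mol⁻¹ min⁻¹)

Now read the same flask earlier, at 2.5 h, with the same constant 0.112 L mol⁻¹ min⁻¹:

f = 37.3%

That neighbour shows 37.3% of D, with 62.7% reacted. It holds 45.6% as L, more than the 11.8% as Q, and 15% of its G is still unbound.

(The data are simulated for substances that don't exist; noise was put on by code.)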